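With a substrate half-life of 8.5 h by the first step in maple, intermediate arrives slowly, so I ask what share of it becomes target.

    substrate + reagent → intermediate + by-product (k1 = 3.7 L mol⁻¹ h⁻¹)
    intermediate ⇌ target (K2 = 1.3, k2 = 0.071 h⁻¹)
    intermediate ⇌ isomer of the product (K3 = 2.8, k3 = 0.042 h⁻¹)
    intermediate → side product (k4 = 0.024 h⁻¹)
    target → over-reaction product (k5 = 6.4 × 10⁻⁵ h⁻¹)
    substrate + target ⇌ idle adduct, settled at all times (K6 = 140 L mol⁻¹)

| flask | substrate | reagent | time | remark |
|---|---|---|---|---|
| elm | 20 mM (fed, over 25.0 h) | 1.10 equiv | 25 h | a stirred flask in which substrate is dosed at a steady rate over 25.0 h without added volume, worked up at 25 h |
| larch | 20 mM | 1.10 equiv (fed, over 25.0 h) | 25 h | all but reagent at the start; reagent goes in evenly over 25.0 h, the run ends at 25 h |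
| ash | 20 mM | 1.10 equiv |  | one stirred flow tank at steady state, fed with the mixture as stated, mean residence time 25 h |
| maple | 20 mM | 1.10 equiv | 25 h | everything together in a closed stirred flask, run for 25 h |

- percent here means substrate units held: one idle adduct counts as two
- what is said of target includes idle adduct
- the stated concentrations are those of everything mixed, before any reaction; amounts are the same in each set-up
- the feed brings no volume worth counting
- in an amount of target, one idle adduct counts as one target
- run time (elm): 25 h

* the set-up with the highest amount of target at the outlet or at the end, in percent of the substrate put in ("none" if the first two lie within 2 percentage points) (elm / larch / ash / maple / none)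
* amount of target at the outlet or at the end, in percent of the substrate put in, elm
* amount of target at the outlet or at the end, in percent of the substrate put in, larch
* amount of target at the outlet or at the end, in percent of the substrate put in, ash
* amount of target at the outlet or at the end, in percent of the substrate put in, maple

**Forward share.** Intermediate leaves towards target, isomer and side product, each rate proportional to [intermediate]. I divide the rate to target by the sum of those rates, so [intermediate] and time cancel. This gives 51.8%, the forward share, the part of intermediate leaving forward that goes to target. Between target and isomer, the same way gives target 62.8% of the pair.

**Balance way.** Equilibrium constants give a second answer for that pair: 31.7% target. The two part, so one of them cheats.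

**Which cheats.** The balance way needs the back steps to have run. In maple, isomer returns with a half-life of 46.2 h, longer than the 25 h run. At charged substrate, the idle adduct leaves 26.3% of target free, so target returns with a half-life near 48.2 h, also longer than the run. This half-life shortens as substrate falls. So I trust the forward way, which is kinetic control, and expect it to read somewhat high.

**My reckoning.** Second-order kinetics, ignoring the adduct, converts 69.1% of the substrate in maple. Multiplying by the forward share gives 35.8% target in maple, an estimate and not a bound. Some converted substrate will still sit as intermediate at the end, so I expect a figure below that. I pick maple as best, though I have reckoned no other flask.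

**Forecast.** The forecast gives elm 11.8%, larch 14.3%, ash 15.2% and maple 23.5%, the last below my estimate for maple, with maple best, reasoning that “having both substrate and reagent at full strength from the start makes the intermediate earliest in the closed flask”.

**Result.** The simulation gives elm 13.6%, larch 14.3%, ash 15.4% and maple 23.2%, so maple is best. At the end of maple, by-product stands at 13.1 mM and intermediate at 15.4%. So 50.0% of the substrate has passed beyond intermediate, and the forward share of that is 25.9%, which stands above the target of maple.

**Second flask.** Elm run with 5.0 mM of substrate ends with by-product at 0.981 mM and intermediate at 8.64%. The forward share then gives 5.69% target. The computed result is 5.17%.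

Its constants come from no measurement; the result is computed.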